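The eleven-membered ring is closed at C10–C11 (numbering of the cycloundec-1-ene-1-carboxylic acid name) by an intramolecular allylboration. The feature exploited is the homoallylic array O–C10–C11–C1(CO2H)=C2 of the ring: an open-chain C10 aldehyde that carries a 2-(alkoxycarbonyl)allylboronate with boron on stereogenic C2 attacks through its methylene terminus C11. One operation forms the C10–C11 bond and the carbocycle, relays the C2 configuration to C10 through the boron-bridged cyclic transition state, sets the E enoate and erases the temporary C2–B bond. The precursor is assembled from 3,3-dimethylglutaric anhydride, 2-bromohexa-1,5-diene and an acrylate by Weinreb ketone synthesis, CBS reduction, cross-metathesis and copper-catalysed allylic borylation.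

Key step: step 13

Numbering: locants C1–C11 in the text are those of the target ring (C1 carries CO2H, C1=C2 is the ring alkene, C5 carries the methylidene, C6 the free hydroxyl, C8 the two methyls, C10 the acyloxy group, C11 is the CH2 between C10 and C1); systematic names of open-chain compounds use their own locants.
Assumption: in step 11 (R,R)-QuinoxP* is taken to deliver the 3R boronate; if the sense of induction is the opposite, the (S,S) ligand is used.

Step 1
Reactants: 1 3,3-dimethylglutaric anhydride
Product: 3 4,4-dimethyloxan-2-one, via sodium 5-hydroxy-3,3-dimethylpentanoate 2 (not isolated)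
Conditions: NaBH4, THF, 0 °C to rt; then 6 M HCl, rt
Reagents that add atoms: none
Why: Borohydride reduction of one carbonyl of the symmetrical cyclic anhydride followed by acid lactonisation (anhydride-to-lactone reduction) should give a single δ-lactone because the two carbonyls are equivalent.

Step 2
Reactants: 3 4,4-dimethyloxan-2-one
Product: 4 5-hydroxy-N-methoxy-N,3,3-trimethylpentanamide
Conditions: MeNH(OMe)·HCl, i-PrMgCl, THF, −20 to 0 °C
Reagents that add atoms: N,O-dimethylhydroxylamine hydrochloride, CNOC.Cl
Why: The magnesium amide opens the lactone by acyl substitution (Weinreb amide formation) and the chelated amide does not react further.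

Step 3
Reactants: 4 5-hydroxy-N-methoxy-N,3,3-trimethylpentanamide
Product: 5 N-methoxy-N,3,3-trimethyl-5-[(triethylsilyl)oxy]pentanamide
Conditions: TESCl, imidazole, CH2Cl2, 0 °C
Reagents that add atoms: chlorotriethylsilane, CC[Si](Cl)(CC)CC
Why: Imidazole-promoted silylation of the primary alcohol blocks relactonisation and installs a group that Swern conditions later convert directly into the aldehyde.

Step 4
Reactants: 6 2,3-dibromoprop-1-ene; 7 allylmagnesium bromide
Product: 8 2-bromohexa-1,5-diene
Conditions: Et2O, 0 °C to rt
Reagents that add atoms: none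
Why: The allyl Grignard reagent displaces the allylic bromide (SN2 and SN2' paths give the same product) while the vinylic bromide is inert.

Step 5
Reactants: 8 2-bromohexa-1,5-diene; 5 N-methoxy-N,3,3-trimethyl-5-[(triethylsilyl)oxy]pentanamide
Product: 11 8,8-dimethyl-5-methylidene-10-[(triethylsilyl)oxy]dec-1-en-6-one, via hexa-1,5-dien-2-yllithium 9 (not isolated), via lithium hemiaminal alkoxide adduct 10 (not isolated)
Conditions: t-BuLi (2 equiv), Et2O, −78 °C; then 5, −78 to −40 °C; AcOH, −78 °C
Reagents that add atoms: none
Why: Bromine–lithium exchange gives the vinyllithium, whose addition to the Weinreb amide stops at the chelated tetrahedral adduct, so the α-methylene ketone is released only on the cold acidic quench (Weinreb ketone synthesis).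

Step 6
Reactants: 11 8,8-dimethyl-5-methylidene-10-[(triethylsilyl)oxy]dec-1-en-6-one
Product: 12 (6S)-8,8-dimethyl-5-methylidene-10-[(triethylsilyl)oxy]dec-1-en-6-ol
Conditions: (R)-Me-CBS oxazaborolidine (0.2 equiv), catecholborane, toluene, −78 °C
Reagents that add atoms: none
Why: In this Corey–Bakshi–Shibata reduction the 2-substituted vinyl group should act as the large substituent and the CH2 group as the small one, so the (R)-catalyst should deliver hydride to give the 6S alcohol, and catecholborane at −78 °C should leave the terminal alkene alone.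

Step 7
Reactants: 12 (6S)-8,8-dimethyl-5-methylidene-10-[(triethylsilyl)oxy]dec-1-en-6-ol
Product: 13 (6S)-6-[(tert-butyldimethylsilyl)oxy]-8,8-dimethyl-5-methylidene-10-[(triethylsilyl)oxy]dec-1-ene
Conditions: TBSOTf, 2,6-lutidine, CH2Cl2, −78 to 0 °C
Reagents that add atoms: tert-butyldimethylsilyl triflate, CC(C)(C)[Si](C)(C)OS(=O)(=O)C(F)(F)F
Why: Silyl triflate silylation of the hindered secondary allylic alcohol under buffered conditions should leave the primary TES ether untouched.

Step 8
Reactants: 14 tert-butyl acrylate; 15 formaldehyde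
Product: 16 tert-butyl 2-(hydroxymethyl)prop-2-enoate
Conditions: 37% aq. HCHO, DABCO, 1,4-dioxane/H2O, rt
Reagents that add atoms: none
Why: The Morita–Baylis–Hillman reaction of an acrylate with formaldehyde under DABCO catalysis is a standard route to 2-(hydroxymethyl)acrylates.

Step 9
Reactants: 16 tert-butyl 2-(hydroxymethyl)prop-2-enoate
Product: 17 tert-butyl 2-{[(methoxycarbonyl)oxy]methyl}prop-2-enoate
Conditions: ClCO2Me, pyridine, CH2Cl2, 0 °C
Reagents that add atoms: methyl chloroformate, COC(Cl)=O
Why: Acylation of the primary allylic alcohol with the chloroformate gives the carbonate that serves as leaving group in step 11.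

Step 10
Reactants: 13 (6S)-6-[(tert-butyldimethylsilyl)oxy]-8,8-dimethyl-5-methylidene-10-[(triethylsilyl)oxy]dec-1-ene; 17 tert-butyl 2-{[(methoxycarbonyl)oxy]methyl}prop-2-enoate
Product: 18 tert-butyl (2E,7S)-7-[(tert-butyldimethylsilyl)oxy]-2-{[(methoxycarbonyl)oxy]methyl}-9,9-dimethyl-6-methylidene-11-[(triethylsilyl)oxy]undec-2-enoate
Conditions: second-generation Hoveyda–Grubbs catalyst (5 mol %), 17 (3 equiv), CH2Cl2, 40 °C
Reagents that add atoms: none
Why: In this olefin cross-metathesis only the unhindered monosubstituted alkene of 13 should react with the 2-substituted acrylate (the 1,1-disubstituted alkene next to the silyloxy carbon is too hindered), and the trisubstituted enoate should form as the more stable E isomer with the chain trans to the ester.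

Step 11
Reactants: 18 tert-butyl (2E,7S)-7-[(tert-butyldimethylsilyl)oxy]-2-{[(methoxycarbonyl)oxy]methyl}-9,9-dimethyl-6-methylidene-11-[(triethylsilyl)oxy]undec-2-enoate
Product: 19 tert-butyl (3R,7S)-7-[(tert-butyldimethylsilyl)oxy]-9,9-dimethyl-2,6-dimethylidene-3-(4,4,5,5-tetramethyl-1,3,2-dioxaborolan-2-yl)-11-[(triethylsilyl)oxy]undecanoate
Conditions: CuCl (5 mol %), (R,R)-QuinoxP* (5 mol %), KOt-Bu (10 mol %), B2pin2 (1.05 equiv), THF, 0 °C
Reagents that add atoms: bis(pinacolato)diboron, CC1(C)OB(OC1(C)C)B1OC(C)(C)C(C)(C)O1
Why: In this copper-catalysed enantioselective γ-selective (SN2') allylic borylation the boryl copper species should add boron to the enoate β-carbon from the face set by the chiral bisphosphine (3R) and the copper enolate should expel the carbonate to leave a terminal methylene, and since only this elimination turns the catalyst over under aprotic conditions the product acrylate should not be borylated again.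

Step 12
Reactants: 19 tert-butyl (3R,7S)-7-[(tert-butyldimethylsilyl)oxy]-9,9-dimethyl-2,6-dimethylidene-3-(4,4,5,5-tetramethyl-1,3,2-dioxaborolan-2-yl)-11-[(triethylsilyl)oxy]undecanoate
Product: 20 tert-butyl (3R,7S)-7-[(tert-butyldimethylsilyl)oxy]-9,9-dimethyl-2,6-dimethylidene-11-oxo-3-(4,4,5,5-tetramethyl-1,3,2-dioxaborolan-2-yl)undecanoate
Conditions: (COCl)2, DMSO, CH2Cl2, −78 to −40 °C; then Et3N, −78 to 0 °C; product used at once in dilute solution
Reagents that add atoms: none
Why: Swern conditions should cleave and oxidise the primary triethylsilyl ether directly to the aldehyde (selective Swern oxidation of primary TES ethers) while the secondary TBS ether, the tert-butyl ester and the ester-deactivated secondary allylboronate survive.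

Step 13
Reactants: 20 tert-butyl (3R,7S)-7-[(tert-butyldimethylsilyl)oxy]-9,9-dimethyl-2,6-dimethylidene-11-oxo-3-(4,4,5,5-tetramethyl-1,3,2-dioxaborolan-2-yl)undecanoate
Product: 22 tert-butyl (1E,6S,10S)-6-[(tert-butyldimethylsilyl)oxy]-10-hydroxy-8,8-dimethyl-5-methylidenecycloundec-1-ene-1-carboxylate, via pinacol borate ester of the ring alcohol 21 (not isolated)
Conditions: toluene, 0.002 M (syringe-pump addition of 20), 100 °C; then aq. NaHCO3
Reagents that add atoms: none
Why: Proposed new method: on heating, the aldehyde oxygen should bind boron and the allyl group should transfer through a six-membered boron-bridged cyclic transition state with allylic transposition (allylboration), so that the methylene terminus C11 bonds to C10 while the C2–B bond breaks and C1=C2 forms; the closest known reactions are intermolecular additions of α-substituted and of 2-(alkoxycarbonyl) allylboronates to aldehydes and intramolecular allylborations that close five- to seven-membered rings, whereas an eleven-membered closure of this kind is not established. The ring closes in an 11-endo mode (all three allyl carbons become ring atoms), with the seven-atom chain C3–C9 spanning the 1,4-positions of the cyclic transition state. Because that chain can bridge only when the C2 and C10 substituents are cis on the six-membered array, the 2R configuration fixed in step 11 should be translated into 10S whatever chair or boat is used, independently of C6. Among the cis arrangements the chair with the C3 chain axial and the C9 chain equatorial should be preferred, since an equatorial C3 chain would eclipse the C1 ester (1,2-allylic strain), and it delivers C3 cis to C11, that is the E enoate. Attack through C11 instead of C2 is inherent to the cyclic mechanism, the pinacol ester does not undergo 1,3-boron shift so boron stays on C2, and the tert-butyl ester should keep the borate from lactonising. Oligomerisation, the competing process, is held back by the 0.002 M concentration, the gem-dimethyl group at C8 and the low intermolecular reactivity of this ester-deactivated secondary boronate.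

Step 14
Reactants: 22 tert-butyl (1E,6S,10S)-6-[(tert-butyldimethylsilyl)oxy]-10-hydroxy-8,8-dimethyl-5-methylidenecycloundec-1-ene-1-carboxylate; 23 3-methylbutanoyl chloride
Product: 24 tert-butyl (1E,6S,10S)-6-[(tert-butyldimethylsilyl)oxy]-8,8-dimethyl-10-[(3-methylbutanoyl)oxy]-5-methylidenecycloundec-1-ene-1-carboxylate
Conditions: pyridine, DMAP (cat.), CH2Cl2, 0 °C to rt
Reagents that add atoms: none
Why: DMAP-catalysed acylation of the only free hydroxyl proceeds with retention at C10, and the tert-butyl ester resists competing lactonisation.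

Step 15
Reactants: 24 tert-butyl (1E,6S,10S)-6-[(tert-butyldimethylsilyl)oxy]-8,8-dimethyl-10-[(3-methylbutanoyl)oxy]-5-methylidenecycloundec-1-ene-1-carboxylate
Product: 26 (1E,6S,10S)-6-hydroxy-8,8-dimethyl-10-[(3-methylbutanoyl)oxy]-5-methylidenecycloundec-1-ene-1-carboxylic acid, via trimethylsilyl ester 25 (not isolated)
Conditions: TMSOTf, 2,6-lutidine, CH2Cl2, 0 °C; then HF·pyridine, THF, 0 °C to rt
Reagents that add atoms: none
Why: Silyl triflate cleavage of the tert-butyl ester under non-protic buffered conditions should spare the exocyclic alkene and allylic oxygen, and fluoride should then remove the silyl ester and the TBS ether without touching the isovalerate (ester cleavage followed by desilylation).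

Compound list
1 | 3,3-dimethylglutaric anhydride (4,4-dimethyloxane-2,6-dione) | CC1(C)CC(=O)OC(=O)C1 | starting material
2 | sodium 5-hydroxy-3,3-dimethylpentanoate (not isolated) | [Na+].[O-]C(=O)CC(C)(C)CCO | intermediate
3 | 4,4-dimethyloxan-2-one | CC1(C)CCOC(=O)C1 | intermediate
4 | 5-hydroxy-N-methoxy-N,3,3-trimethylpentanamide | CON(C)C(=O)CC(C)(C)CCO | intermediate
5 | N-methoxy-N,3,3-trimethyl-5-[(triethylsilyl)oxy]pentanamide | CC[Si](CC)(CC)OCCC(C)(C)CC(=O)N(C)OC | intermediate
6 | 2,3-dibromoprop-1-ene | C=C(Br)CBr | starting material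
7 | allylmagnesium bromide | C=CC[Mg]Br | starting material
8 | 2-bromohexa-1,5-diene | C=CCCC(Br)=C | intermediate
9 | hexa-1,5-dien-2-yllithium (not isolated) | [Li]C(=C)CCC=C | intermediate
10 | lithium hemiaminal alkoxide adduct of 9 and 5 (not isolated) | CC[Si](CC)(CC)OCCC(C)(C)CC(O[Li])(N(C)OC)C(=C)CCC=C | intermediate
11 | 8,8-dimethyl-5-methylidene-10-[(triethylsilyl)oxy]dec-1-en-6-one | CC[Si](CC)(CC)OCCC(C)(C)CC(=O)C(=C)CCC=C | intermediate
12 | (6S)-8,8-dimethyl-5-methylidene-10-[(triethylsilyl)oxy]dec-1-en-6-ol | CC[Si](CC)(CC)OCCC(C)(C)C[C@H](O)C(=C)CCC=C | intermediate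
13 | (6S)-6-[(tert-butyldimethylsilyl)oxy]-8,8-dimethyl-5-methylidene-10-[(triethylsilyl)oxy]dec-1-ene | CC[Si](CC)(CC)OCCC(C)(C)C[C@H](O[Si](C)(C)C(C)(C)C)C(=C)CCC=C | intermediate
14 | tert-butyl acrylate | C=CC(=O)OC(C)(C)C | starting material
15 | formaldehyde | C=O | starting material
16 | tert-butyl 2-(hydroxymethyl)prop-2-enoate | C=C(CO)C(=O)OC(C)(C)C | intermediate
17 | tert-butyl 2-{[(methoxycarbonyl)oxy]methyl}prop-2-enoate | C=C(COC(=O)OC)C(=O)OC(C)(C)C | intermediate
18 | tert-butyl (2E,7S)-7-[(tert-butyldimethylsilyl)oxy]-2-{[(methoxycarbonyl)oxy]methyl}-9,9-dimethyl-6-methylidene-11-[(triethylsilyl)oxy]undec-2-enoate | CC[Si](CC)(CC)OCCC(C)(C)C[C@H](O[Si](C)(C)C(C)(C)C)C(=C)CC/C=C(/C(=O)OC(C)(C)C)COC(=O)OC | intermediate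
19 | tert-butyl (3R,7S)-7-[(tert-butyldimethylsilyl)oxy]-9,9-dimethyl-2,6-dimethylidene-3-(4,4,5,5-tetramethyl-1,3,2-dioxaborolan-2-yl)-11-[(triethylsilyl)oxy]undecanoate | CC[Si](CC)(CC)OCCC(C)(C)C[C@H](O[Si](C)(C)C(C)(C)C)C(=C)CC[C@@H](B1OC(C)(C)C(C)(C)O1)C(=C)C(=O)OC(C)(C)C | intermediate
20 | tert-butyl (3R,7S)-7-[(tert-butyldimethylsilyl)oxy]-9,9-dimethyl-2,6-dimethylidene-11-oxo-3-(4,4,5,5-tetramethyl-1,3,2-dioxaborolan-2-yl)undecanoate | O=CCC(C)(C)C[C@H](O[Si](C)(C)C(C)(C)C)C(=C)CC[C@@H](B1OC(C)(C)C(C)(C)O1)C(=C)C(=O)OC(C)(C)C | intermediate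
21 | pinacol borate ester of 22 at the C10 oxygen (not isolated) | C=C1CC/C=C(/C(=O)OC(C)(C)C)C[C@@H](OB2OC(C)(C)C(C)(C)O2)CC(C)(C)C[C@@H]1O[Si](C)(C)C(C)(C)C | intermediate
22 | tert-butyl (1E,6S,10S)-6-[(tert-butyldimethylsilyl)oxy]-10-hydroxy-8,8-dimethyl-5-methylidenecycloundec-1-ene-1-carboxylate | C=C1CC/C=C(/C(=O)OC(C)(C)C)C[C@@H](O)CC(C)(C)C[C@@H]1O[Si](C)(C)C(C)(C)C | intermediate
23 | 3-methylbutanoyl chloride (isovaleryl chloride) | CC(C)CC(Cl)=O | starting material
24 | tert-butyl (1E,6S,10S)-6-[(tert-butyldimethylsilyl)oxy]-8,8-dimethyl-10-[(3-methylbutanoyl)oxy]-5-methylidenecycloundec-1-ene-1-carboxylate | C=C1CC/C=C(/C(=O)OC(C)(C)C)C[C@@H](OC(=O)CC(C)C)CC(C)(C)C[C@@H]1O[Si](C)(C)C(C)(C)C | intermediate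
25 | trimethylsilyl ester of the C1 acid with the C6 TBS ether still in place (not isolated) | C=C1CC/C=C(/C(=O)O[Si](C)(C)C)C[C@@H](OC(=O)CC(C)C)CC(C)(C)C[C@@H]1O[Si](C)(C)C(C)(C)C | intermediate
26 | (1E,6S,10S)-6-hydroxy-8,8-dimethyl-10-[(3-methylbutanoyl)oxy]-5-methylidenecycloundec-1-ene-1-carboxylic acid (CNP0400752.1) | C=C1CC/C=C(/C(=O)O)C[C@@H](OC(=O)CC(C)C)CC(C)(C)C[C@@H]1O | target

Total step count: 15. Longest linear sequence: 12 steps (1, 2, 3, 5, 6, 7, 10, 11, 12, 13, 14, 15).

Steps most likely to fail

Step 13 (Proposed new method). The intramolecular allyl transfer may be slower than intermolecular allylboration or than thermal decay of 20 (protodeboronation, polymerisation of the acrylate), so that oligomers form instead of the eleven-membered ring. The fallback uses a known reaction type, the Lewis-acid Hosomi–Sakurai ring closure of a 2-(alkoxycarbonyl)allylsilane onto an aldehyde, and sets out from 18. Copper-catalysed γ-selective allylic silylation with PhMe2Si–Bpin (CuCl, NaOt-Bu, THF, 0 °C) should give the allylsilane tert-butyl (7S)-7-[(tert-butyldimethylsilyl)oxy]-3-[dimethyl(phenyl)silyl]-9,9-dimethyl-2,6-dimethylidene-11-[(triethylsilyl)oxy]undecanoate F1. Swern oxidation of its primary TES ether as in step 12 should give the silyl aldehyde F2. BF3·OEt2 in CH2Cl2 at −78 °C and 0.002 M should then form the C10–C11 bond by anti SE2' attack of the methylene terminus through an open transition state, and the fallback comes back to the route at 22. Because this open transition state does not relay chirality, the C10 epimer of 22, tert-butyl (1E,6S,10R)-6-[(tert-butyldimethylsilyl)oxy]-10-hydroxy-8,8-dimethyl-5-methylidenecycloundec-1-ene-1-carboxylate F3, may accompany 22. It is separated and esterified with 3-methylbutanoic acid under Mitsunobu conditions (PPh3, DIAD, toluene) with inversion, which gives 24, so both epimers converge.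

Step 11. Boron may be delivered with poor face selectivity, or the product acrylate may take up a second boryl group. The fallback gives up reagent control of C2 and makes the endgame stereoconvergent. It sets out from 18 with an achiral catalyst (CuCl, Xantphos, KOt-Bu, B2pin2 1.0 equiv, THF), which should give 19 together with its 3S epimer F4. The mixture is carried through steps 12 and 13, where F4 should give the 3S aldehyde F5, the 10R borate F6 and, after work-up, the 10R alcohol F3 beside 22. The diastereomers 22 and F3 are separated by chromatography; 22 is acylated as in step 14 and F3 is inverted by Mitsunobu esterification with 3-methylbutanoic acid, so the fallback comes back to the route at 24.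

Step 6. Facial discrimination between the 2-substituted vinyl group and the neopentyl-type CH2 group may be insufficient, and an enantiomeric deficit at C6 cannot be corrected later.

Further compounds
F1 | step 13 | tert-butyl (7S)-7-[(tert-butyldimethylsilyl)oxy]-3-[dimethyl(phenyl)silyl]-9,9-dimethyl-2,6-dimethylidene-11-[(triethylsilyl)oxy]undecanoate (C3 epimers) | CC[Si](CC)(CC)OCCC(C)(C)C[C@H](O[Si](C)(C)C(C)(C)C)C(=C)CCC([Si](C)(C)c1ccccc1)C(=C)C(=O)OC(C)(C)C
F2 | step 13 | tert-butyl (7S)-7-[(tert-butyldimethylsilyl)oxy]-3-[dimethyl(phenyl)silyl]-9,9-dimethyl-2,6-dimethylidene-11-oxoundecanoate (C3 epimers) | O=CCC(C)(C)C[C@H](O[Si](C)(C)C(C)(C)C)C(=C)CCC([Si](C)(C)c1ccccc1)C(=C)C(=O)OC(C)(C)C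
F3 | step 13 | tert-butyl (1E,6S,10R)-6-[(tert-butyldimethylsilyl)oxy]-10-hydroxy-8,8-dimethyl-5-methylidenecycloundec-1-ene-1-carboxylate | C=C1CC/C=C(/C(=O)OC(C)(C)C)C[C@H](O)CC(C)(C)C[C@@H]1O[Si](C)(C)C(C)(C)C
F4 | step 11 | tert-butyl (3S,7S)-7-[(tert-butyldimethylsilyl)oxy]-9,9-dimethyl-2,6-dimethylidene-3-(4,4,5,5-tetramethyl-1,3,2-dioxaborolan-2-yl)-11-[(triethylsilyl)oxy]undecanoate | CC[Si](CC)(CC)OCCC(C)(C)C[C@H](O[Si](C)(C)C(C)(C)C)C(=C)CC[C@H](B1OC(C)(C)C(C)(C)O1)C(=C)C(=O)OC(C)(C)C
F5 | step 11 | tert-butyl (3S,7S)-7-[(tert-butyldimethylsilyl)oxy]-9,9-dimethyl-2,6-dimethylidene-11-oxo-3-(4,4,5,5-tetramethyl-1,3,2-dioxaborolan-2-yl)undecanoate | O=CCC(C)(C)C[C@H](O[Si](C)(C)C(C)(C)C)C(=C)CC[C@H](B1OC(C)(C)C(C)(C)O1)C(=C)C(=O)OC(C)(C)C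
F6 | step 11 | pinacol borate ester of F3 at the C10 oxygen | C=C1CC/C=C(/C(=O)OC(C)(C)C)C[C@H](OB2OC(C)(C)C(C)(C)O2)CC(C)(C)C[C@@H]1O[Si](C)(C)C(C)(C)C
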